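**Assumption:** the target has no stereocentres (the SMILES contains none), so "single enantiomer" is vacuous. The only sp3 stereocentre in the route (C-2 of 4) is racemic and is destroyed in the key step.

## Retrosynthetic overview
1. Kuwanon B (**1**) ⇐ MOM-protected flavone **2** (MOM cleavage) ⇐ phloroglucinol (**3**) + α-prenyl aroylacetate **4**. This is the key step: desymmetrizing C-acylation of the C3-symmetric triol by an acylketene, with cyclodehydration forming the γ-pyranone and the 5,7-dihydroxy A ring together.
2. **4** ⇐ ethyl aroylacetate **5** ⇐ aryl methyl ketone **6** ⇐ directed ortho-metalation of MOM-chromene **7** ⇐ chromenol **8**.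
3. **8** ⇐ dehydrogenative aromatization of tetrahydrochromenone **9** ⇐ 1,3-cyclohexanedione (**10**) + prenal (**11**). This fixes the angular 5-oxygenated chromene regiospecifically.
4. Ring order: dimethylpyran on the non-aromatic dione, then aromatization of the B ring, then the pyranone and A ring in one operation.

## Route

**Step 1**
Reactants: **10** 1,3-cyclohexanedione; **11** prenal (3-methylbut-2-enal)
Product: **9** 2,2-dimethyl-2,6,7,8-tetrahydro-5H-chromen-5-one
Conditions: EDDA (10 mol%), MeCN, 60 °C
Reagents that add atoms: none
Why: Knoevenagel condensation gives a 1-oxatriene that undergoes 6π-oxa-electrocyclization (Knoevenagel/electrocyclization). The pyran O ends up on one dione carbonyl carbon and the CH=CH on C-2, so the remaining C=O sits next to C-4a, which is the angular 5-oxygenation pattern.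

**Step 2**
Reactants: **9**
Product: **8** 2,2-dimethyl-2H-chromen-5-ol
Conditions: Pd(TFA)₂ (10 mol%), 2-Me₂N-pyridine (20 mol%), O₂ (1 atm), DMSO, 80 °C
Reagents that add atoms: none
Why: Pd-catalysed aerobic dehydrogenation of the cyclohexenone (loss of one H₂) gives the dienone, which tautomerizes to the phenol. It aromatizes the B ring without any regiochemical ambiguity.

**Step 3**
Reactants: **8**; **12** MOMCl
Product: **7** 5-(methoxymethoxy)-2,2-dimethyl-2H-chromene
Conditions: i-Pr₂NEt, CH₂Cl₂, 0 °C → rt
Reagents that add atoms: MOMCl, COCCl
Why: Williamson-type O-protection. The phenol must be masked so that the later β-ketoester cannot close onto it to form a 4-hydroxycoumarin, and so that it can act as a directing group.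

**Step 4**
Reactants: **7**; **13** N-methoxy-N-methylacetamide
Product: **6** 1-[5-(methoxymethoxy)-2,2-dimethyl-2H-chromen-6-yl]ethan-1-one
Conditions: s-BuLi, TMEDA, THF, −78 °C; then **13**, −78 °C → rt
Reagents that add atoms: N-methoxy-N-methylacetamide, CC(=O)N(C)OC
Why: directed ortho-metalation. The MOM-ether oxygen directs lithiation to C-6, the only free ortho position, and the Weinreb amide stops at the ketone.

**Step 5**
Reactants: **6**; **14** diethyl carbonate
Product: **5** ethyl 3-[5-(methoxymethoxy)-2,2-dimethyl-2H-chromen-6-yl]-3-oxopropanoate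
Conditions: NaH (3 equiv), (EtO)₂CO (5 equiv), THF, reflux
Reagents that add atoms: diethyl carbonate, CCOC(=O)OCC
Why: Claisen-type C-acylation of the ketone enolate gives the aroylacetate.

**Step 6**
Reactants: **5**; **15** prenyl bromide
Product: **4** ethyl 2-{[5-(methoxymethoxy)-2,2-dimethyl-2H-chromen-6-yl]carbonyl}-5-methylhex-4-enoate (racemic)
Conditions: K₂CO₃, KI (cat.), acetone, 50 °C
Reagents that add atoms: prenyl bromide, CC(C)=CCBr
Why: the soft, stabilized β-ketoester enolate undergoes SN2 C-alkylation at the α-carbon, installing the future C-3 prenyl. The new sp3 stereocentre is racemic and irrelevant, because it becomes sp2 in Step 7.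

**Step 7**
Reactants: **4**; **3** phloroglucinol (3 equiv)
Product: **2** 5,7-dihydroxy-2-[5-(methoxymethoxy)-2,2-dimethyl-2H-chromen-6-yl]-3-(3-methylbut-2-en-1-yl)-4H-chromen-4-one
Conditions: Ph₂O, 200–210 °C, 1 h, N₂ stream to remove EtOH and H₂O
Reagents that add atoms: none (phloroglucinol is a reactant)
Why: Proposed new method: thermolysis of **4** expels EtOH to give the aroyl(prenyl)acylketene. The neutral phloroglucinol, acting as a tri-enol/triketone equivalent, is C-acylated once (desymmetrization), and the product is deactivated toward a second acylation. The resulting 2-acylphloroglucinol 1,3-diketone then cyclodehydrates (ortho-OH onto the aryl ketone) to the 3-prenylflavone. The closest known chemistry is the thermal Simonis-type chromone synthesis of chrysin from phloroglucinol and ethyl benzoylacetate, here extended to an α-substituted, ortho-substituted aroylacetate. No stereocentre is formed.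

**Step 8**
Reactants: **2**
Product: **1** Kuwanon B
Conditions: ZnBr₂ (5 equiv), n-PrSH (10 equiv), CH₂Cl₂, 0 °C → rt
Reagents that add atoms: none (MOM is removed)
Why: Lewis-acid/thiol MOM cleavage is mild enough to spare the prenyl alkene, the acid-labile 2,2-dimethylchromene and the flavone. The product is achiral.

**Check against the target SMILES:** 3-prenyl, 5,7-dihydroxychromone, and a B ring attached at C-1′ with 2′-OH and a 3′,4′-fused 2,2-dimethyl-2H-pyran whose O is on C-4′. This is the 5-hydroxy-2,2-dimethylchromen-6-yl unit built in Steps 1–4. All atoms balance, and no stereochemistry is required.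

## Compound list
1 | Kuwanon B, 5,7-dihydroxy-2-(5-hydroxy-2,2-dimethyl-2H-chromen-6-yl)-3-prenylchromen-4-one | CC(C)=CCc1c(-c2ccc3OC(C)(C)C=Cc3c2O)oc2cc(O)cc(O)c2c1=O | target
2 | MOM-protected flavone | CC(C)=CCc1c(-c2ccc3OC(C)(C)C=Cc3c2OCOC)oc2cc(O)cc(O)c2c1=O | intermediate
3 | phloroglucinol | Oc1cc(O)cc(O)c1 | starting material
4 | ethyl 2-(aroyl)-5-methylhex-4-enoate (racemic) | CCOC(=O)C(CC=C(C)C)C(=O)c1ccc2OC(C)(C)C=Cc2c1OCOC | intermediate
5 | ethyl 3-aryl-3-oxopropanoate | CCOC(=O)CC(=O)c1ccc2OC(C)(C)C=Cc2c1OCOC | intermediate
6 | 6-acetyl-5-(MOM-oxy)-2,2-dimethylchromene | CC(=O)c1ccc2OC(C)(C)C=Cc2c1OCOC | intermediate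
7 | 5-(methoxymethoxy)-2,2-dimethyl-2H-chromene | CC1(C)C=Cc2c(OCOC)cccc2O1 | intermediate
8 | 2,2-dimethyl-2H-chromen-5-ol | CC1(C)C=Cc2c(O)cccc2O1 | intermediate
9 | 2,2-dimethyl-2,6,7,8-tetrahydro-5H-chromen-5-one | CC1(C)C=CC2=C(O1)CCCC2=O | intermediate
10 | 1,3-cyclohexanedione | O=C1CCCC(=O)C1 | starting material
11 | prenal | CC(C)=CC=O | starting material
12 | chloromethyl methyl ether (MOMCl) | COCCl | starting material
13 | N-methoxy-N-methylacetamide | CC(=O)N(C)OC | starting material
14 | diethyl carbonate | CCOC(=O)OCC | starting material
15 | prenyl bromide | CC(C)=CCBr | starting material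

**Total steps:** 8. **Longest linear sequence:** 8 (10 → 9 → 8 → 7 → 6 → 5 → 4 → 2 → 1).

**Three steps most likely to fail**
1. **Step 7** (thermal acylketene annulation). The hindered α-prenyl, ortho-substituted ketoester could stall at the diketone or lose the MOM group at 200 °C. *Fallback:* make the ketone ArCOCH₂CH₂CH=CMe₂ from **4** by saponification and decarboxylation, then do a Claisen condensation (LiHMDS) with methyl 2,4,6-tris(MOM-oxy)benzoate. Cyclodehydrate the resulting diketone with HCl/MeOH, which also removes the MOM groups.
2. **Step 2** (aerobic dehydrogenation). The chromene C=C may be oxidized or the substrate over-oxidized. *Fallback:* stepwise α-bromination with CuBr₂, then LiBr/Li₂CO₃ elimination in DMF and tautomerization to the phenol.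
3. **Step 4** (ortho-lithiation). Competing C-8 lithiation or chromene decomposition is possible. *Fallback:* reverse the order, with a BF₃·OEt₂/AcOH ortho-acetylation of free phenol **8**, then MOM protection of the resulting 6-acetyl-5-hydroxychromene to give **6**.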